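**Retrosynthetic overview**
1. Acid 13 comes from ethyl ester 12, and 12 from phosphonoacetate 11 by Horner–Wadsworth–Emmons methylenation with formaldehyde, so the exocyclic C=CH2 is made last.
2. 11 comes from the linear aldehyde 5 and the dienyl phosphonate 8 in one flask: the C4–C5 bond by amine-catalysed 1,6-addition, the O1–C2 bond by oxa-Michael closure after reduction of C6. This closes the only ring (the oxane) and sets both stereocentres.
3. Enabling feature: in the oxane (O1, C2 acrylate-bearing, C3, C4, C5 chain-bearing, C6) the O1–C2 bond is the β-alkoxy bond of the acrylate, C5 is the α-carbon of the C6H2–O1 unit (a latent aldehyde α-position), and C3–C4 map onto the γ,δ-carbons of a 2-phosphono-2,4-dienoate. The phosphonate activates both conjugate additions and leaves in the methylenation.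
4. 5 comes from (2E,6E)-farnesyl bromide and a three-carbon acetal Grignard reagent; 8 comes from acrolein and triethyl phosphonoacetate.

Key step: step 4

Remark on the chemistry: the (R)-diarylprolinol silyl ether is assumed to deliver the electrophile to the same enamine face as in its established additions to terminal CH2= acceptors, which corresponds to (S) at C5 of the (2R,5S) trans-oxane.

Step 1
Reactants: 1 2-(2-bromoethyl)-1,3-dioxolane; 2 (2E,6E)-farnesyl bromide
Product: 4 2-[(4E,8E)-5,9,13-trimethyltetradeca-4,8,12-trien-1-yl]-1,3-dioxolane, via Grignard reagent 3 (not isolated)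
Conditions: Mg, THF, 25 °C; then 2, Li2CuCl4 (3 mol %), THF, −10 to 0 °C
Reagents that add atoms: none
Why: Copper-catalysed Grignard allylic coupling: the primary alkylmagnesium 3 should displace the primary allylic bromide at the α-carbon with retention of the (E,E) geometry, the acetal being inert to the organometallic.

Step 2
Reactants: 4 2-[(4E,8E)-5,9,13-trimethyltetradeca-4,8,12-trien-1-yl]-1,3-dioxolane
Product: 5 (5E,9E)-6,10,14-trimethylpentadeca-5,9,13-trienal
Conditions: TsOH·H2O (10 mol %), THF–H2O (4:1), 45 °C
Reagents that add atoms: water, O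
Why: Acid-catalysed acetal hydrolysis under dilute, mildly acidic conditions should free the aldehyde without protonating the trisubstituted alkenes.

Step 3
Reactants: 6 triethyl phosphonoacetate; 7 acrolein
Product: 8 ethyl 2-(diethoxyphosphoryl)penta-2,4-dienoate (E/Z mixture)
Conditions: TiCl4, N-methylmorpholine, THF, 0 to 23 °C
Reagents that add atoms: none
Why: Knoevenagel condensation (titanium enolate adds 1,2 to the aldehyde, then dehydration) should give the doubly activated diene, whose E/Z isomers converge later; it is used freshly prepared.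

Step 4
Reactants: 5 (5E,9E)-6,10,14-trimethylpentadeca-5,9,13-trienal; 8 ethyl 2-(diethoxyphosphoryl)penta-2,4-dienoate
Product: 11 ethyl 2-(diethoxyphosphoryl)-2-{(2R,5S)-5-[(3E,7E)-4,8,12-trimethyltrideca-3,7,11-trien-1-yl]oxan-2-yl}acetate (epimer mixture at the phosphorus-bearing carbon), via formyl phosphonoenoate 9 (not isolated), via hydroxy phosphonoenoate 10 (not isolated)
Conditions: (R)-2-{bis[3,5-bis(trifluoromethyl)phenyl][(trimethylsilyl)oxy]methyl}pyrrolidine (10 mol %), PhCO2H (10 mol %), CHCl3, 0 °C; then EtOH, CeCl3·7H2O, NaBH4, −40 °C; then DBU (0.5 equiv), 23 °C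
Reagents that add atoms: none
Why: Proposed new method: The amine condenses with 5 to the (E)-enamine, whose α-carbon adds to the unsubstituted δ-terminus of 8 (1,6-addition, the charge carried by the phosphonoacetate), protonation and hydrolysis release aldehyde 9 and the amine, CeCl3-assisted borohydride reduction gives alcohol 10, and DBU re-conjugates the phosphonoenoate and lets the primary alkoxide add to C2. The closest known reaction types are the diarylprolinol silyl ether-catalysed conjugate addition of aldehydes to ethyl 2-(diethoxyphosphoryl)acrylate with in-flask borohydride reduction, amine-catalysed 1,6-additions of aldehydes to doubly activated 1,3-dienes, and base-mediated oxa-Michael closure of hydroxy alkylidene phosphonoacetates; what is new is the 1,6-addition to a 2-phosphono-2,4-dienoate. The oxane closes by 6-exo-trig oxa-Michael addition. C5 is set by the catalyst: the bulky diaryl(silyloxy)methyl group of the (R)-amine blocks one enamine face, so the diene should add to the open face and give the (S)-centre. C2 is set by the substrate under thermodynamic control: the oxa-Michael addition is reversible under DBU and should settle on the chair with the C2 arm and the C5 chain both equatorial (trans, 2R,5S), while the phosphorus-bearing carbon forms as an epimer mixture that step 5 erases. The step needs 1,6- over 1,4-addition (secured by the unhindered CH2 terminus against the substituted β-carbon), aldehyde over enoate reduction (secured by CeCl3 at −40 °C) and retention of configuration at the α-branched aldehyde (secured by reducing it in the same flask).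

Step 5
Reactants: 11 ethyl 2-(diethoxyphosphoryl)-2-{(2R,5S)-5-[(3E,7E)-4,8,12-trimethyltrideca-3,7,11-trien-1-yl]oxan-2-yl}acetate
Product: 12 ethyl 2-{(2R,5S)-5-[(3E,7E)-4,8,12-trimethyltrideca-3,7,11-trien-1-yl]oxan-2-yl}prop-2-enoate
Conditions: 37% aq. HCHO, K2CO3, THF, 23 to 45 °C
Reagents that add atoms: formaldehyde, C=O
Why: Horner–Wadsworth–Emmons olefination: the phosphonate carbanion adds to formaldehyde and expels diethyl phosphate to give the 1,1-disubstituted alkene; the ring stereocentres are not involved, and any ring-opened material should re-close under the same reversible, trans-favouring conditions before olefination.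

Step 6
Reactants: 12 ethyl 2-{(2R,5S)-5-[(3E,7E)-4,8,12-trimethyltrideca-3,7,11-trien-1-yl]oxan-2-yl}prop-2-enoate
Product: 13 rhopaloic acid A, 2-{(2R,5S)-5-[(3E,7E)-4,8,12-trimethyltrideca-3,7,11-trien-1-yl]oxan-2-yl}prop-2-enoic acid
Conditions: LiOH·H2O, THF–H2O (3:1), 23 °C; then 1 M HCl to pH 4, 0 °C
Reagents that add atoms: lithium hydroxide, [Li+].[OH-]
Why: Ester saponification (acyl–oxygen cleavage by hydroxide) followed by mild acidification should give the acid without touching the stereocentres or the alkenes.

**Compound list**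
1 | 2-(2-bromoethyl)-1,3-dioxolane | BrCCC1OCCO1 | starting material
2 | (2E,6E)-farnesyl bromide, (2E,6E)-1-bromo-3,7,11-trimethyldodeca-2,6,10-triene | BrC/C=C(\C)CC/C=C(\C)CCC=C(C)C | starting material
3 | [2-(1,3-dioxolan-2-yl)ethyl]magnesium bromide | Br[Mg]CCC1OCCO1 | intermediate
4 | 2-[(4E,8E)-5,9,13-trimethyltetradeca-4,8,12-trien-1-yl]-1,3-dioxolane | C1COC(O1)CCC/C=C(\C)CC/C=C(\C)CCC=C(C)C | intermediate
5 | (5E,9E)-6,10,14-trimethylpentadeca-5,9,13-trienal | O=CCCC/C=C(\C)CC/C=C(\C)CCC=C(C)C | intermediate
6 | triethyl phosphonoacetate | CCOC(=O)CP(=O)(OCC)OCC | starting material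
7 | acrolein | C=CC=O | starting material
8 | ethyl 2-(diethoxyphosphoryl)penta-2,4-dienoate (E/Z mixture) | C=CC=C(C(=O)OCC)P(=O)(OCC)OCC | intermediate
9 | ethyl (6S,9E,13E)-2-(diethoxyphosphoryl)-6-formyl-10,14,18-trimethylnonadeca-2,9,13,17-tetraenoate (2-ene drawn; 2E/Z and 3-ene isomers interconvert) | O=C[C@@H](CC/C=C(\C)CC/C=C(\C)CCC=C(C)C)CCC=C(C(=O)OCC)P(=O)(OCC)OCC | intermediate
10 | ethyl (6S,9E,13E)-2-(diethoxyphosphoryl)-6-(hydroxymethyl)-10,14,18-trimethylnonadeca-2,9,13,17-tetraenoate | OC[C@@H](CC/C=C(\C)CC/C=C(\C)CCC=C(C)C)CCC=C(C(=O)OCC)P(=O)(OCC)OCC | intermediate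
11 | ethyl 2-(diethoxyphosphoryl)-2-{(2R,5S)-5-[(3E,7E)-4,8,12-trimethyltrideca-3,7,11-trien-1-yl]oxan-2-yl}acetate | CCOC(=O)C([C@H]1CC[C@H](CC/C=C(\C)CC/C=C(\C)CCC=C(C)C)CO1)P(=O)(OCC)OCC | intermediate
12 | ethyl 2-{(2R,5S)-5-[(3E,7E)-4,8,12-trimethyltrideca-3,7,11-trien-1-yl]oxan-2-yl}prop-2-enoate | C=C(C(=O)OCC)[C@H]1CC[C@H](CC/C=C(\C)CC/C=C(\C)CCC=C(C)C)CO1 | intermediate
13 | rhopaloic acid A | C=C(C(=O)O)[C@H]1CC[C@H](CC/C=C(\C)CC/C=C(\C)CCC=C(C)C)CO1 | target

**Step count and risks**
Total step count: 6. Longest linear sequence: 5 steps (1, 2, 4, 5, 6); step 3 is a one-step side branch.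

Steps most likely to fail:

Step 4 (proposed new method). The enamine may add 1,4 at the substituted β-carbon. The zwitterionic adduct may close by a Mannich-type ring closure (a formal cycloaddition that ties up the amine). The diene may oligomerise, or the α-branched aldehyde may re-enolise before reduction and lose enantiomeric purity. The ring closure may also stop short of full trans selectivity. The fallback uses known chemistry, sets out from 5 and comes back at 11, forming the two bonds in separate operations. Pinnick oxidation of 5 (NaClO2, NaH2PO4, 2-methyl-2-butene) should give (5E,9E)-6,10,14-trimethylpentadeca-5,9,13-trienoic acid F1. Its mixed pivalic anhydride acylates lithiated (4R)-4-benzyl-1,3-oxazolidin-2-one to (4R)-4-benzyl-3-[(5E,9E)-6,10,14-trimethylpentadeca-5,9,13-trienoyl]-1,3-oxazolidin-2-one F2. The chlorotitanium enolate (TiCl3(OiPr), iPr2NEt, CH2Cl2, 0 °C) adds to methyl acrylate under auxiliary control to methyl (4S,7E,11E)-4-[(4R)-4-benzyl-2-oxo-1,3-oxazolidine-3-carbonyl]-8,12,16-trimethylheptadeca-7,11,15-trienoate F3. LiBH4 (Et2O, 0 °C) reduces the imide carbonyl and the hydroxy ester lactonises to (5S)-5-[(3E,7E)-4,8,12-trimethyltrideca-3,7,11-trien-1-yl]oxan-2-one F4. DIBAL-H at −78 °C gives the lactol (5S)-5-[(3E,7E)-4,8,12-trimethyltrideca-3,7,11-trien-1-yl]oxan-2-ol F5. Knoevenagel condensation of F5 with 6, followed by oxa-Michael closure under DBU, returns to 11.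

Step 3. The phosphonoacetate enolate may add 1,4 to acrolein instead of to the carbonyl, acrolein may polymerise, and the diene may dimerise on isolation. The fallback masks the vinyl group, sets out from 6 and 7 and comes back at 8. Conjugate addition of benzeneselenol to 7 gives 3-(phenylselanyl)propanal F6. Knoevenagel condensation with 6 (TiCl4, N-methylmorpholine), now without a competing Michael site, gives ethyl 2-(diethoxyphosphoryl)-5-(phenylselanyl)pent-2-enoate F7. Oxidation with H2O2 and syn-elimination of the selenoxide at 23 °C releases 8 just before use.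

Step 6. Hydroxide may add to the acrylate or open the ring by β-alkoxide elimination during saponification of the unsaturated ester. The fallback reverses the order of hydrolysis and olefination, sets out from 11 and comes back at 13. Saponification of 11 with LiOH gives 2-(diethoxyphosphoryl)-2-{(2R,5S)-5-[(3E,7E)-4,8,12-trimethyltrideca-3,7,11-trien-1-yl]oxan-2-yl}acetic acid F8. Horner–Wadsworth–Emmons reaction of its dianion with aqueous formaldehyde and K2CO3 gives 13 directly after mild acidification, so the acrylate ester is never exposed to hydroxide.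

Further compounds
F1 | step 4 | (5E,9E)-6,10,14-trimethylpentadeca-5,9,13-trienoic acid | OC(=O)CCC/C=C(\C)CC/C=C(\C)CCC=C(C)C
F2 | step 4 | (4R)-4-benzyl-3-[(5E,9E)-6,10,14-trimethylpentadeca-5,9,13-trienoyl]-1,3-oxazolidin-2-one | O=C(CCC/C=C(\C)CC/C=C(\C)CCC=C(C)C)N1[C@H](Cc2ccccc2)COC1=O
F3 | step 4 | methyl (4S,7E,11E)-4-[(4R)-4-benzyl-2-oxo-1,3-oxazolidine-3-carbonyl]-8,12,16-trimethylheptadeca-7,11,15-trienoate | COC(=O)CC[C@H](CC/C=C(\C)CC/C=C(\C)CCC=C(C)C)C(=O)N1[C@H](Cc2ccccc2)COC1=O
F4 | step 4 | (5S)-5-[(3E,7E)-4,8,12-trimethyltrideca-3,7,11-trien-1-yl]oxan-2-one | O=C1CC[C@H](CC/C=C(\C)CC/C=C(\C)CCC=C(C)C)CO1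
F5 | step 4 | (5S)-5-[(3E,7E)-4,8,12-trimethyltrideca-3,7,11-trien-1-yl]oxan-2-ol (anomer mixture) | OC1CC[C@H](CC/C=C(\C)CC/C=C(\C)CCC=C(C)C)CO1
F6 | step 3 | 3-(phenylselanyl)propanal | O=CCC[Se]c1ccccc1
F7 | step 3 | ethyl 2-(diethoxyphosphoryl)-5-(phenylselanyl)pent-2-enoate | CCOC(=O)C(=CCC[Se]c1ccccc1)P(=O)(OCC)OCC
F8 | step 6 | 2-(diethoxyphosphoryl)-2-{(2R,5S)-5-[(3E,7E)-4,8,12-trimethyltrideca-3,7,11-trien-1-yl]oxan-2-yl}acetic acid | OC(=O)C([C@H]1CC[C@H](CC/C=C(\C)CC/C=C(\C)CCC=C(C)C)CO1)P(=O)(OCC)OCC
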